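At early times the flask holds substrate and solid reagent, with [partner] rising from zero at the start; the steps to side product A and side product B need no partner, while the step to target does.

in all of them: substrate 30 mM; solid reagent 150 mM; time 10 min

| flask | temperature |
|---|---|
| autumn | 0 °C |
| dusk | 20 °C |
| spring | 40 °C |

    target → over-reaction product (k1 = 0.00644 s⁻¹, Ea1 = 82.0 kJ mol⁻¹)
    2 partner → self-condensation product (k2 = 0.0789 M⁻¹ s⁻¹, Ea2 = 57.0 kJ mol⁻¹)
    solid reagent ⇌ partner, rate k3*(cs3 - [partner]) while solid is left; crystals form when [partner] > cs3 (cs3 = 24 mM, k3 = 0.00161 s⁻¹)
    substrate → side product A (k4 = 0.00693 s⁻¹, Ea4 = 72.0 kJ mol⁻¹)
    substrate + partner → target (k5 = 0.212 M⁻¹ s⁻¹, Ea5 = 45.0 kJ mol⁻¹)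
    2 substrate → side product B (k6 = 0.0683 M⁻¹ s⁻¹, Ea6 = 65.0 kJ mol⁻¹)
    (constants at 20 °C)

- in percentages every species weighs as the substrate in it: one side product B counts as two
- a step written with two of one species runs at k times the square of its concentration and takes two of it each time
- as a solid, counted per litre of solution: solid reagent
- all constants are for 20 °C and move with temperature by the activation energies
- at the start none of the solid reagent is in solution

1. the flask with the highest share of target in all that became target or side product A or side product B or over-reaction product ("all alike" if they lie within 1.5 percentage points) (autumn / dusk / spring / all alike)
2. share of target in all that became target or side product A or side product B or over-reaction product, autumn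
3. share of target in all that became target or side product A or side product B or over-reaction product, dusk
4. share of target in all that became target or side product A or side product B or over-reaction product, spring

My bench rule is to count turnovers: a first-order step acting by itself makes k·t of them in a run and leaves exp(−k·t) of what it acts on, 4.98% at a count of 3. For substrate going to side product A, the count is 0.478 in autumn, 4.16 at dusk and 27.4 in spring. For target going to over-reaction product, the dusk count is 3.86, so target made at the very start of the dusk flask keeps 2.11% by the end.

But the rule stops at the step that makes target. Substrate meets partner with a pseudo-first-order constant k[partner], and [partner] climbs from zero, so no fixed count exists. Its clock is the dissolving time, 10.4 min, and the scheme gives dissolving no activation energy. I therefore divide the rate constant of substrate's loss to side product A by the dissolving coefficient. Autumn gives 0.495, dusk 4.30 and spring 28.4. This is the head start: the turnovers that loss makes during one dissolving time. Its border is 1. Autumn lies below it, while dusk and spring lie above. Warming speeds the target-forming step too, but it has the lowest activation energy of the steps that have one. I commit to autumn as the best flask and give no share by hand.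

The forecast gives autumn, with 18.5% for autumn, 0.9% for dusk and 0% for spring, on the grounds: “Partner dissolves slowly and its rate does not rise with temperature”.

The simulation gives autumn, with shares of 19.1%, 0.688% and 0% for autumn, dusk and spring. In autumn, at a head start of 0.495, substrate and partner stood together: at 5.00 min there were 63.6% of substrate and 7.65 mM of partner, and at the end 39.1% of substrate and 11.6% of target. At dusk, at a head start of 4.30, half the substrate was converted within 1.14 min, well inside the dissolving time, and the end held 72.5% of side product A and 0.685% of target.

A flask like autumn kept at −15 °C has a head start of 0.0784, further below the border than autumn, so I expect substrate to wait for partner better there. Computed, that flask ends with 80% of its substrate left and a share of 36.4%, above autumn's.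

The constants were set for the occasion; the result is computed.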